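**Retrosynthetic overview**
- The target is a trans-2,3-diaryl-1,4-benzodioxane, the dehydro-dimer of piceatannol. Both C–O bonds of the dioxane ring are cut, giving piceatannol ortho-quinone (the O=C–C=O unit) and the stilbene C=C of a second piceatannol, as in the presumed biosynthetic oxidative coupling.
- The dioxane ring is the only ring made. Its first bond joins the quinone oxygen meta to the styryl group to the olefinic carbon that carries the resorcinol ring; this bond sets the absolute configuration under a chiral phosphoric acid. The para-phenol then closes onto the resulting para-quinone methide, giving the trans ring.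
- Piceatannol is a catalogue compound and is bought; both halves of the target, all four benzene rings and the (E)-olefin come from it, so the synthesis is a single operation.

Assumption: the target SMILES encodes the trans-(2S,3S) isomer; the sense of induction of the chiral acid cannot be predicted, so the enantiomer used is the one for which a first analytical run shows the (2S,3S) product in excess.

Locants: in piceatannol, C7 is the olefinic carbon on the catechol ring and C8 the one on the resorcinol ring.

**Step 1**
Reactants: 1 piceatannol [4-[(E)-2-(3,5-dihydroxyphenyl)ethenyl]benzene-1,2-diol] (two molecules: one is dehydrogenated in the flask to 2, the other supplies the C7=C8 bond)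
Product: 4 (2S,3S)-2-(3,4-dihydroxyphenyl)-3-(3,5-dihydroxyphenyl)-6-[(E)-2-(3,5-dihydroxyphenyl)ethenyl]-2,3-dihydro-1,4-benzodioxine (target), via piceatannol ortho-quinone 2 (not isolated), via para-quinone methide aryl ether 3 (not isolated)
Conditions: 2,3-dichloro-5,6-dicyano-1,4-benzoquinone (DDQ, 0.45 equiv, syringe pump, 8 h), 3,3'-bis(2,4,6-triisopropylphenyl)-1,1'-binaphthyl-2,2'-diyl hydrogen phosphate (10 mol %, the enantiomer that delivers the (2S,3S) product), 4 Å MS, EtOAc/CH2Cl2 1:1 (0.02 M), −40 °C, dark, argon; C18 chromatography, then chiral-phase HPLC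
Reagents that add atoms: none
Why: Proposed new method: DDQ dehydrogenates the catechol of one piceatannol to ortho-quinone 2, and the chiral phosphoric acid is meant to bridge a quinone carbonyl oxygen (P–OH donor) and the 4-OH of a second piceatannol (P=O acceptor), so that the vinylogous-phenol carbon C8 attacks from one enantiotopic face the quinone oxygen meta to the styryl group (this leaves the developing phenoxide on the para oxygen, the more acidic and conjugated one) to give para-quinone methide 3 with the first stereocentre, after which the para-phenol adds 1,6 to C7 (oxa-Michael, reversible under the acid, hence trans) to give the (2S,3S)-benzodioxane, the 2,3-transposed regioisomer being the expected by-product removed on C18; the closest known reactions are the racemic silver-oxide dehydrodimerisation of catechol phenylpropanoids to trans-1,4-benzodioxanes, the inverse-electron-demand oxa-Diels–Alder reaction of ortho-quinones with styrenes, and chiral-phosphoric-acid-catalysed formal cycloadditions of quinones with hydroxystyrenes.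

**Compound list**
1 | piceatannol, 4-[(E)-2-(3,5-dihydroxyphenyl)ethenyl]benzene-1,2-diol | Oc1cc(O)cc(/C=C/c2ccc(O)c(O)c2)c1 | starting material
2 | piceatannol ortho-quinone, 4-[(E)-2-(3,5-dihydroxyphenyl)ethenyl]cyclohexa-3,5-diene-1,2-dione | O=C1C=CC(/C=C/c2cc(O)cc(O)c2)=CC1=O | intermediate
3 | para-quinone methide aryl ether, 2-hydroxy-4-[(2R)-2-(3,5-dihydroxyphenyl)-2-{5-[(E)-2-(3,5-dihydroxyphenyl)ethenyl]-2-hydroxyphenoxy}ethylidene]cyclohexa-2,5-dien-1-one (ylidene geometry open; same spatial arrangement at the ether carbon as C3 of 4) | Oc1cc(O)cc(/C=C/c2ccc(O)c(O[C@@H](c3cc(O)cc(O)c3)C=C3C=CC(=O)C(O)=C3)c2)c1 | intermediate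
4 | (2S,3S)-2-(3,4-dihydroxyphenyl)-3-(3,5-dihydroxyphenyl)-6-[(E)-2-(3,5-dihydroxyphenyl)ethenyl]-2,3-dihydro-1,4-benzodioxine | Oc1cc(O)cc(/C=C/c2ccc3c(c2)O[C@@H](c2cc(O)cc(O)c2)[C@H](c2ccc(O)c(O)c2)O3)c1 | target

**Totals**
Total step count: 1. Longest linear sequence: 1 (piceatannol to target).

**Most likely failures and fallbacks**
The route has a single step, so the three entries are the three unrelated ways in which step 1 can fail.

First, step 1 may give poor asymmetric induction. Six free phenols and a polar solvent compete for the hydrogen bonds of the catalyst, the hydroquinone formed from DDQ is an achiral acid, and any uncatalysed or radical coupling gives racemate. The fallback sets out from 1 and comes back at 4. It gives up catalyst control: 1 is dehydrodimerised with Ag2O (0.6 equiv, acetone/benzene 1:2, rt, dark) without chiral additive. Intermediate 3 then forms together with its mirror image, the (2S)-configured para-quinone methide aryl ether F1, and ring closure gives 4 together with an equal amount of the (2R,3R)-enantiomer F2. The two are separated by preparative HPLC on an amylose tris(3,5-dimethylphenylcarbamate) phase.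

Second, step 1 may give the wrong regiochemistry. The styryl group biases the two quinone oxygens only modestly, so the 2,3-transposed benzodioxane may dominate. The fallback sets out from 1 and comes back at 4. It replaces the quinone partner by one with a decisive bias.
- 3,4-Dihydroxybenzaldehyde is oxidised on its own (Ag2CO3 on Celite, MeCN, −30 °C, filtered cold) to 4-formyl-1,2-benzoquinone F3.
- F3 is added slowly to 1 and the same chiral acid (as the enantiomer that gives the drawn configuration) at −60 °C. The formyl group makes the para oxygen by far the better phenoxide, so C8 of 1 goes to the meta oxygen and gives the formyl-substituted para-quinone methide aryl ether F4.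
- F4 closes in the flask to (2S,3S)-2-(3,4-dihydroxyphenyl)-3-(3,5-dihydroxyphenyl)-2,3-dihydro-1,4-benzodioxine-6-carbaldehyde F5.
- Wittig olefination of F5 with the ylide from (3,5-dihydroxybenzyl)triphenylphosphonium bromide (excess KOtBu, THF) gives 4 mixed with the (Z)-stilbene isomer F6.
- F6 is converted into 4 with catalytic diphenyl disulfide (PhSSPh) in refluxing THF under visible light.
- The known weakness of this fallback is hydrogen exchange between F3 and 1, which would give 2 and return the reaction to the path of step 1; the low temperature and slow addition are there to suppress it.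

Third, step 1 may fail on chemoselectivity. The free resorcinol rings are carbon nucleophiles towards the quinone, and the catechol of the product can be oxidised in turn, so oligomers may consume the material. The fallback sets out from 1 and comes back at 4. It masks the four resorcinol oxygens.
- PhB(OH)2 (1.05 equiv, MgSO4, THF, rt) ties up the catechol of 1 as the catechol phenylboronate F7.
- Ac2O/pyridine at 0 °C acetylates the two resorcinol oxygens, giving the boronate diacetate F8.
- Aqueous acetone hydrolyses the boronate and gives 3,5-di-O-acetylpiceatannol F9.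
- F9 is submitted to the conditions of step 1. It passes through 3,5-di-O-acetylpiceatannol ortho-quinone F10 and the tetra-O-acetylated para-quinone methide aryl ether F11, and gives the tetra-O-acetylated benzodioxane F12.
- Catalytic HCl in degassed MeOH removes the acetates and gives 4.

**Further compounds**
F1 | step 1 | 2-hydroxy-4-[(2S)-2-(3,5-dihydroxyphenyl)-2-{5-[(E)-2-(3,5-dihydroxyphenyl)ethenyl]-2-hydroxyphenoxy}ethylidene]cyclohexa-2,5-dien-1-one (enantiomer of 3) | Oc1cc(O)cc(/C=C/c2ccc(O)c(O[C@H](c3cc(O)cc(O)c3)C=C3C=CC(=O)C(O)=C3)c2)c1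
F2 | step 1 | (2R,3R)-2-(3,4-dihydroxyphenyl)-3-(3,5-dihydroxyphenyl)-6-[(E)-2-(3,5-dihydroxyphenyl)ethenyl]-2,3-dihydro-1,4-benzodioxine (enantiomer of 4) | Oc1cc(O)cc(/C=C/c2ccc3c(c2)O[C@H](c2cc(O)cc(O)c2)[C@@H](c2ccc(O)c(O)c2)O3)c1
F3 | step 1 | 4-formyl-1,2-benzoquinone (3,4-dioxocyclohexa-1,5-diene-1-carbaldehyde) | O=CC1=CC(=O)C(=O)C=C1
F4 | step 1 | 4-hydroxy-3-{[(1R)-1-(3,5-dihydroxyphenyl)-2-(3-hydroxy-4-oxocyclohexa-2,5-dien-1-ylidene)ethyl]oxy}benzaldehyde | O=Cc1ccc(O)c(O[C@@H](c2cc(O)cc(O)c2)C=C2C=CC(=O)C(O)=C2)c1
F5 | step 1 | (2S,3S)-2-(3,4-dihydroxyphenyl)-3-(3,5-dihydroxyphenyl)-2,3-dihydro-1,4-benzodioxine-6-carbaldehyde | O=Cc1ccc2c(c1)O[C@@H](c1cc(O)cc(O)c1)[C@H](c1ccc(O)c(O)c1)O2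
F6 | step 1 | (2S,3S)-2-(3,4-dihydroxyphenyl)-3-(3,5-dihydroxyphenyl)-6-[(Z)-2-(3,5-dihydroxyphenyl)ethenyl]-2,3-dihydro-1,4-benzodioxine | Oc1cc(O)cc(/C=C\c2ccc3c(c2)O[C@@H](c2cc(O)cc(O)c2)[C@H](c2ccc(O)c(O)c2)O3)c1
F7 | step 1 | 5-[(E)-2-(2-phenyl-1,3,2-benzodioxaborol-5-yl)ethenyl]benzene-1,3-diol (catechol phenylboronate of 1) | Oc1cc(O)cc(/C=C/c2ccc3OB(c4ccccc4)Oc3c2)c1
F8 | step 1 | 5-[(E)-2-(2-phenyl-1,3,2-benzodioxaborol-5-yl)ethenyl]-1,3-phenylene diacetate | CC(=O)Oc1cc(OC(C)=O)cc(/C=C/c2ccc3OB(c4ccccc4)Oc3c2)c1
F9 | step 1 | 3,5-di-O-acetylpiceatannol, 5-[(E)-2-(3,4-dihydroxyphenyl)ethenyl]-1,3-phenylene diacetate | CC(=O)Oc1cc(OC(C)=O)cc(/C=C/c2ccc(O)c(O)c2)c1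
F10 | step 1 | 3,5-di-O-acetylpiceatannol ortho-quinone, 5-[(E)-2-(3,4-dioxocyclohexa-1,5-dien-1-yl)ethenyl]-1,3-phenylene diacetate | CC(=O)Oc1cc(OC(C)=O)cc(/C=C/C2=CC(=O)C(=O)C=C2)c1
F11 | step 1 | 4-[(2R)-2-[3,5-bis(acetyloxy)phenyl]-2-{5-[(E)-2-[3,5-bis(acetyloxy)phenyl]ethenyl]-2-hydroxyphenoxy}ethylidene]-2-hydroxycyclohexa-2,5-dien-1-one | CC(=O)Oc1cc(OC(C)=O)cc(/C=C/c2ccc(O)c(O[C@@H](c3cc(OC(C)=O)cc(OC(C)=O)c3)C=C3C=CC(=O)C(O)=C3)c2)c1
F12 | step 1 | (2S,3S)-3-(3,5-diacetoxyphenyl)-6-[(E)-2-(3,5-diacetoxyphenyl)ethenyl]-2-(3,4-dihydroxyphenyl)-2,3-dihydro-1,4-benzodioxine | CC(=O)Oc1cc(OC(C)=O)cc(/C=C/c2ccc3c(c2)O[C@@H](c2cc(OC(C)=O)cc(OC(C)=O)c2)[C@H](c2ccc(O)c(O)c2)O3)c1
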